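**Retrosynthetic overview**
- The target comes from its tri-O-acetate by a lipase-catalysed global deacetylation under neutral, non-aqueous conditions, so the free hydroquinone and the tertiary styryl carbinol never see acid or base.
- The (E)-styrene C–C bond is cut by a Mizoroki–Heck disconnection into a tertiary vinyl carbinol (ring A part) and 2-iodo-1,4-phenylene diacetate.
- The salicylaldehyde CHO comes from Mg-mediated ortho-formylation of a 4-alkyl-3,5-dimethylphenol. The vinyl carbinol comes from Zn-mediated reductive opening of a 2,3-epoxy iodide. The stereocentre comes from a Ti/tartrate-catalysed Sharpless asymmetric epoxidation of an (E)-trisubstituted allylic alcohol.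
- The allylic alcohol comes from a homobenzylic terminal alkyne by Zr-catalysed carboalumination and formaldehyde trapping. The alkyne comes from a benzylic bromide and lithiated 1-(trimethylsilyl)propyne.
- Rings: both benzene rings are bought intact. The only ring made is a transient oxirane (step 7), opened again in step 9.

Assumption: the carbinol stereocentre of the given SMILES is (S) by CIP analysis, and 4-hydroxy-2,6-dimethylbenzaldehyde, 1-(trimethylsilyl)propyne and 2-iodo-1,4-dimethoxybenzene are bought.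

**Route**

Step 1
Reactants: 1 4-hydroxy-2,6-dimethylbenzaldehyde
Product: 2 2,6-dimethyl-4-[(triisopropylsilyl)oxy]benzaldehyde
Conditions: TIPSCl, imidazole, DMF, rt
Reagents that add atoms: chlorotriisopropylsilane (TIPSCl), CC(C)[Si](Cl)(C(C)C)C(C)C
Why: Imidazole-promoted O-silylation of the phenol gives a bulky aryl TIPS ether that survives the organolithium, organoaluminium and Ti/peroxide steps and is later removed with fluoride.

Step 2
Reactants: 2 2,6-dimethyl-4-[(triisopropylsilyl)oxy]benzaldehyde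
Product: 3 {2,6-dimethyl-4-[(triisopropylsilyl)oxy]phenyl}methanol
Conditions: NaBH4, THF/MeOH, 0 °C
Reagents that add atoms: none
Why: Borohydride reduction of the aryl aldehyde to the benzylic alcohol is chemoselective and leaves the silyl ether alone.

Step 3
Reactants: 3 {2,6-dimethyl-4-[(triisopropylsilyl)oxy]phenyl}methanol
Product: 4 [4-(bromomethyl)-3,5-dimethylphenoxy]triisopropylsilane
Conditions: PBr3 (0.4 equiv), Et2O, 0 °C; used crude at once
Reagents that add atoms: phosphorus tribromide, BrP(Br)Br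
Why: PBr3 bromination of an activated benzylic alcohol is fast at 0 °C, and the electron-rich benzylic bromide is carried on without storage.

Step 4
Reactants: 4 [4-(bromomethyl)-3,5-dimethylphenoxy]triisopropylsilane; 5 1-(trimethylsilyl)propyne
Product: 7 triisopropyl{3,5-dimethyl-4-[4-(trimethylsilyl)but-3-yn-1-yl]phenoxy}silane, via 3-lithio-1-(trimethylsilyl)propyne 6 (not isolated)
Conditions: 5, n-BuLi, THF, −78 °C; then 4, −78 → 0 °C
Reagents that add atoms: none
Why: Corey-type propargylation, in which the silyl-capped propargyl lithium alkylates the benzylic bromide by SN2 at its CH2 terminus and the TMS group suppresses allene formation.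

Step 5
Reactants: 7 triisopropyl{3,5-dimethyl-4-[4-(trimethylsilyl)but-3-yn-1-yl]phenoxy}silane
Product: 8 [4-(but-3-yn-1-yl)-3,5-dimethylphenoxy]triisopropylsilane
Conditions: AgNO3 (10 mol%), acetone/H2O, rt
Reagents that add atoms: none
Why: Silver-catalysed protodesilylation cleaves only the C(sp)–Si bond and spares the aryl O–TIPS ether, which carbonate/methanol or fluoride could attack.

Step 6
Reactants: 8 [4-(but-3-yn-1-yl)-3,5-dimethylphenoxy]triisopropylsilane
Product: 11 (2E)-3-methyl-5-{2,6-dimethyl-4-[(triisopropylsilyl)oxy]phenyl}pent-2-en-1-ol, via (E)-alkenyldimethylalane 9 (not isolated), via lithium alkenylaluminate 10 (not isolated)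
Conditions: AlMe3 (3 equiv), Cp2ZrCl2 (25 mol%), CH2Cl2, 0 °C → rt; n-BuLi, THF, −78 °C; (CH2O)n, → rt; aq. Rochelle salt
Reagents that add atoms: trimethylaluminium, C[Al](C)C; paraformaldehyde (as formaldehyde), C=O
Why: Negishi Zr-catalysed methylalumination is a syn carbometalation that puts Me on the internal carbon (>98% E), and the derived aluminate adds to formaldehyde with retention of alkene geometry.

Step 7
Reactants: 11 (2E)-3-methyl-5-{2,6-dimethyl-4-[(triisopropylsilyl)oxy]phenyl}pent-2-en-1-ol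
Product: 12 [(2S,3S)-3-methyl-3-(2-{2,6-dimethyl-4-[(triisopropylsilyl)oxy]phenyl}ethyl)oxiran-2-yl]methanol
Conditions: Ti(OiPr)4 (10 mol%), L-(+)-DIPT (12 mol%), t-BuOOH, 4 Å MS, CH2Cl2, −20 °C
Reagents that add atoms: tert-butyl hydroperoxide, CC(C)(C)OO
Why: Katsuki–Sharpless catalytic asymmetric epoxidation with L-(+)-tartrate gives the (2S,3S)-epoxy alcohol from this geraniol-type (E)-allylic alcohol (typically 90–95% ee, checked by chiral HPLC), which fixes the future carbinol carbon as S.

Step 8
Reactants: 12 [(2S,3S)-3-methyl-3-(2-{2,6-dimethyl-4-[(triisopropylsilyl)oxy]phenyl}ethyl)oxiran-2-yl]methanol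
Product: 13 (2S,3R)-3-(iodomethyl)-2-methyl-2-(2-{2,6-dimethyl-4-[(triisopropylsilyl)oxy]phenyl}ethyl)oxirane
Conditions: PPh3, I2, imidazole, THF, 0 °C
Reagents that add atoms: iodine, II
Why: Appel-type (Garegg–Samuelsson) iodination converts the primary alcohol to the iodide under near-neutral conditions without touching the epoxide stereocentres (the descriptor change at the CH carbon is only a CIP priority change).

Step 9
Reactants: 13 (2S,3R)-3-(iodomethyl)-2-methyl-2-(2-{2,6-dimethyl-4-[(triisopropylsilyl)oxy]phenyl}ethyl)oxirane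
Product: 14 (3S)-3-methyl-5-{2,6-dimethyl-4-[(triisopropylsilyl)oxy]phenyl}pent-1-en-3-ol
Conditions: Zn dust, EtOH, 70 °C
Reagents that add atoms: none
Why: Zinc insertion into the C–I bond followed by β-elimination of the epoxide oxygen (reductive epoxide opening) gives the tertiary vinyl carbinol, and the C3–O bond with its S configuration is never broken.

Step 10
Reactants: 14 (3S)-3-methyl-5-{2,6-dimethyl-4-[(triisopropylsilyl)oxy]phenyl}pent-1-en-3-ol
Product: 15 4-[(3S)-3-hydroxy-3-methylpent-4-en-1-yl]-3,5-dimethylphenol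
Conditions: TBAF/AcOH (1:1), THF, 0 °C
Reagents that add atoms: none
Why: Fluoride cleaves the aryl silyl ether, and the acetic acid buffer keeps the medium neutral so the tertiary allylic alcohol is untouched.

Step 11
Reactants: 15 4-[(3S)-3-hydroxy-3-methylpent-4-en-1-yl]-3,5-dimethylphenol
Product: 17 6-hydroxy-3-[(3S)-3-hydroxy-3-methylpent-4-en-1-yl]-2,4-dimethylbenzaldehyde, via salicyl alcohol 16 (not isolated)
Conditions: MgCl2, Et3N, (CH2O)n, THF, reflux; cold aq. NH4Cl
Reagents that add atoms: paraformaldehyde (as formaldehyde), C=O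
Why: Casnati–Skattebøl ortho-formylation, in which the magnesium phenoxide delivers formaldehyde to the ortho carbon and the salicyl alcohol is oxidised in situ by hydride transfer to a second formaldehyde; the para position is blocked and the two ortho positions are equivalent, so one isomer forms under non-acidic conditions.

Step 12
Reactants: 17 6-hydroxy-3-[(3S)-3-hydroxy-3-methylpent-4-en-1-yl]-2,4-dimethylbenzaldehyde
Product: 18 2-formyl-4-[(3S)-3-hydroxy-3-methylpent-4-en-1-yl]-3,5-dimethylphenyl acetate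
Conditions: Ac2O (1.1 equiv), Et3N, DMAP (2 mol%), CH2Cl2, 0 °C
Reagents that add atoms: acetic anhydride, CC(=O)OC(C)=O
Why: The phenol is acetylated selectively (the tertiary alcohol is far slower at 0 °C), which masks the phenoxide that could otherwise direct Pd to the formyl C–H during the Heck step.

Step 13
Reactants: 19 2-iodo-1,4-dimethoxybenzene
Product: 20 2-iodobenzene-1,4-diol
Conditions: BBr3, CH2Cl2, −78 °C → rt; H2O
Reagents that add atoms: none
Why: BBr3-mediated aryl methyl ether cleavage leaves the aryl iodide intact.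

Step 14
Reactants: 20 2-iodobenzene-1,4-diol
Product: 21 2-iodo-1,4-phenylene diacetate
Conditions: Ac2O, pyridine, rt
Reagents that add atoms: acetic anhydride, CC(=O)OC(C)=O
Why: Exhaustive O-acetylation makes the hydroquinone non-oxidisable and installs the ester handles for the enzymatic end-game.

Step 15
Reactants: 18 2-formyl-4-[(3S)-3-hydroxy-3-methylpent-4-en-1-yl]-3,5-dimethylphenyl acetate; 21 2-iodo-1,4-phenylene diacetate
Product: 22 2-[(1E,3S)-5-(4-acetoxy-3-formyl-2,6-dimethylphenyl)-3-hydroxy-3-methylpent-1-en-1-yl]-1,4-phenylene diacetate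
Conditions: Pd(OAc)2 (5 mol%), P(o-tol)3 (10 mol%), Et3N, MeCN, 80 °C
Reagents that add atoms: none
Why: Mizoroki–Heck arylation of the terminal vinyl carbon, in which syn β-hydride elimination can only use the benzylic H because the carbinol carbon is quaternary, gives the (E)-styrene with the stereocentre untouched and the aryl acetates tolerated.

Step 16
Reactants: 22 2-[(1E,3S)-5-(4-acetoxy-3-formyl-2,6-dimethylphenyl)-3-hydroxy-3-methylpent-1-en-1-yl]-1,4-phenylene diacetate
Product: 23 3-[(3S,4E)-5-(2,5-dihydroxyphenyl)-3-hydroxy-3-methylpent-4-en-1-yl]-6-hydroxy-2,4-dimethylbenzaldehyde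
Conditions: lipase (immobilised Candida antarctica lipase B, Novozym 435), n-BuOH, MTBE, 40 °C, Ar; filter and evaporate
Reagents that add atoms: none
Why: Lipase-catalysed transesterification (serine-hydrolase acyl-enzyme, acetyl passed to n-butanol) removes the three aryl acetates at neutral pH without water, so the tertiary styryl carbinol is not ionised towards a chromene, the hydroquinone is not oxidised, and the enzyme does not acylate the tertiary alcohol.

**Compound list**
1 | 4-hydroxy-2,6-dimethylbenzaldehyde | Cc1cc(O)cc(C)c1C=O | starting material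
2 | 2,6-dimethyl-4-[(triisopropylsilyl)oxy]benzaldehyde | Cc1cc(O[Si](C(C)C)(C(C)C)C(C)C)cc(C)c1C=O | intermediate
3 | {2,6-dimethyl-4-[(triisopropylsilyl)oxy]phenyl}methanol | Cc1cc(O[Si](C(C)C)(C(C)C)C(C)C)cc(C)c1CO | intermediate
4 | [4-(bromomethyl)-3,5-dimethylphenoxy]triisopropylsilane | Cc1cc(O[Si](C(C)C)(C(C)C)C(C)C)cc(C)c1CBr | intermediate
5 | 1-(trimethylsilyl)propyne | CC#C[Si](C)(C)C | starting material
6 | 3-lithio-1-(trimethylsilyl)propyne (formed in the flask) | [Li]CC#C[Si](C)(C)C | intermediate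
7 | triisopropyl{3,5-dimethyl-4-[4-(trimethylsilyl)but-3-yn-1-yl]phenoxy}silane | Cc1cc(O[Si](C(C)C)(C(C)C)C(C)C)cc(C)c1CCC#C[Si](C)(C)C | intermediate
8 | [4-(but-3-yn-1-yl)-3,5-dimethylphenoxy]triisopropylsilane | Cc1cc(O[Si](C(C)C)(C(C)C)C(C)C)cc(C)c1CCC#C | intermediate
9 | dimethyl[(1E)-2-methyl-4-{2,6-dimethyl-4-[(triisopropylsilyl)oxy]phenyl}but-1-en-1-yl]alane (formed in the flask) | Cc1cc(O[Si](C(C)C)(C(C)C)C(C)C)cc(C)c1CC/C(C)=C/[Al](C)C | intermediate
10 | lithium butyl(dimethyl)[(1E)-2-methyl-4-{2,6-dimethyl-4-[(triisopropylsilyl)oxy]phenyl}but-1-en-1-yl]aluminate (formed in the flask) | Cc1cc(O[Si](C(C)C)(C(C)C)C(C)C)cc(C)c1CC/C(C)=C/[Al-](C)(C)CCCC.[Li+] | intermediate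
11 | (2E)-3-methyl-5-{2,6-dimethyl-4-[(triisopropylsilyl)oxy]phenyl}pent-2-en-1-ol | Cc1cc(O[Si](C(C)C)(C(C)C)C(C)C)cc(C)c1CC/C(C)=C/CO | intermediate
12 | [(2S,3S)-3-methyl-3-(2-{2,6-dimethyl-4-[(triisopropylsilyl)oxy]phenyl}ethyl)oxiran-2-yl]methanol | Cc1cc(O[Si](C(C)C)(C(C)C)C(C)C)cc(C)c1CC[C@]1(C)O[C@H]1CO | intermediate
13 | (2S,3R)-3-(iodomethyl)-2-methyl-2-(2-{2,6-dimethyl-4-[(triisopropylsilyl)oxy]phenyl}ethyl)oxirane | Cc1cc(O[Si](C(C)C)(C(C)C)C(C)C)cc(C)c1CC[C@]1(C)O[C@H]1CI | intermediate
14 | (3S)-3-methyl-5-{2,6-dimethyl-4-[(triisopropylsilyl)oxy]phenyl}pent-1-en-3-ol | Cc1cc(O[Si](C(C)C)(C(C)C)C(C)C)cc(C)c1CC[C@](C)(O)C=C | intermediate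
15 | 4-[(3S)-3-hydroxy-3-methylpent-4-en-1-yl]-3,5-dimethylphenol | Cc1cc(O)cc(C)c1CC[C@](C)(O)C=C | intermediate
16 | 2-(hydroxymethyl)-4-[(3S)-3-hydroxy-3-methylpent-4-en-1-yl]-3,5-dimethylphenol (formed in the flask) | Cc1cc(O)c(CO)c(C)c1CC[C@](C)(O)C=C | intermediate
17 | 6-hydroxy-3-[(3S)-3-hydroxy-3-methylpent-4-en-1-yl]-2,4-dimethylbenzaldehyde | Cc1cc(O)c(C=O)c(C)c1CC[C@](C)(O)C=C | intermediate
18 | 2-formyl-4-[(3S)-3-hydroxy-3-methylpent-4-en-1-yl]-3,5-dimethylphenyl acetate | Cc1cc(OC(C)=O)c(C=O)c(C)c1CC[C@](C)(O)C=C | intermediate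
19 | 2-iodo-1,4-dimethoxybenzene | COc1ccc(OC)c(I)c1 | starting material
20 | 2-iodobenzene-1,4-diol | Oc1ccc(O)c(I)c1 | intermediate
21 | 2-iodo-1,4-phenylene diacetate | CC(=O)Oc1ccc(OC(C)=O)c(I)c1 | intermediate
22 | 2-[(1E,3S)-5-(4-acetoxy-3-formyl-2,6-dimethylphenyl)-3-hydroxy-3-methylpent-1-en-1-yl]-1,4-phenylene diacetate | Cc1cc(OC(C)=O)c(C=O)c(C)c1CC[C@](C)(O)/C=C/c1cc(OC(C)=O)ccc1OC(C)=O | intermediate
23 | 3-[(3S,4E)-5-(2,5-dihydroxyphenyl)-3-hydroxy-3-methylpent-4-en-1-yl]-6-hydroxy-2,4-dimethylbenzaldehyde | Cc1cc(O)c(C=O)c(C)c1CC[C@](C)(O)/C=C/c1cc(O)ccc1O | target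

**Step count**
Total steps: 16. Longest linear sequence: 14 (steps 1–12, 15, 16); steps 13–14 are a two-step side branch.

**Three steps most likely to fail, with fallbacks**

Step 11 (ortho-formylation next to a free tertiary allylic alcohol; risk of low conversion or over-reaction with formaldehyde). The fallback sets out from 15. NBS with catalytic i-Pr2NH in CH2Cl2 at −78 → 0 °C brominates the only free ring position type (para blocked, both ortho positions equivalent) to give 2-bromo-4-[(3S)-3-hydroxy-3-methylpent-4-en-1-yl]-3,5-dimethylphenol F1. Treatment with n-BuLi (3.3 equiv, THF, −78 °C; two O–H deprotonations, then Br/Li exchange) and a DMF quench with neutral work-up then gives the salicylaldehyde. The fallback comes back to the route at 17.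

Step 15 (Heck coupling of an ortho-substituted aryl iodide with a hindered tertiary allylic alcohol in the presence of an aryl aldehyde). The fallback sets out from 21 and 18. Stille vinylation of 21 (tributyl(vinyl)stannane, Pd(PPh3)4, toluene, 90 °C) gives 2-ethenyl-1,4-phenylene diacetate F2. Olefin cross-metathesis of 18 with excess F2 (Hoveyda–Grubbs II, CH2Cl2, 40 °C) then forms the (E)-styrene with loss of ethene, since the tertiary allylic alcohol does not homodimerise. The fallback comes back to the route at 22.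

Step 16 (the lipase may stall on the hindered acetate ortho to the formyl group). The fallback sets out from 17 and changes the protecting-group plan so that the enzyme only has to cleave the two hydroquinone acetates. TBSCl/imidazole in DMF gives 6-[(tert-butyldimethylsilyl)oxy]-3-[(3S)-3-hydroxy-3-methylpent-4-en-1-yl]-2,4-dimethylbenzaldehyde F3. The same Heck coupling with 21 gives 2-[(1E,3S)-5-{4-[(tert-butyldimethylsilyl)oxy]-3-formyl-2,6-dimethylphenyl}-3-hydroxy-3-methylpent-1-en-1-yl]-1,4-phenylene diacetate F4. TBAF/AcOH (1:1) in THF at 0 °C removes the silyl group to give 2-[(1E,3S)-5-(3-formyl-4-hydroxy-2,6-dimethylphenyl)-3-hydroxy-3-methylpent-1-en-1-yl]-1,4-phenylene diacetate F5. The same lipase/n-BuOH alcoholysis then frees the hydroquinone as the last operation. The fallback comes back to the route at 23.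

**Further compounds**
F1 | step 11 | 2-bromo-4-[(3S)-3-hydroxy-3-methylpent-4-en-1-yl]-3,5-dimethylphenol | Cc1cc(O)c(Br)c(C)c1CC[C@](C)(O)C=C
F2 | step 15 | 2-ethenyl-1,4-phenylene diacetate | CC(=O)Oc1ccc(OC(C)=O)c(C=C)c1
F3 | step 16 | 6-[(tert-butyldimethylsilyl)oxy]-3-[(3S)-3-hydroxy-3-methylpent-4-en-1-yl]-2,4-dimethylbenzaldehyde | Cc1cc(O[Si](C)(C)C(C)(C)C)c(C=O)c(C)c1CC[C@](C)(O)C=C
F4 | step 16 | 2-[(1E,3S)-5-{4-[(tert-butyldimethylsilyl)oxy]-3-formyl-2,6-dimethylphenyl}-3-hydroxy-3-methylpent-1-en-1-yl]-1,4-phenylene diacetate | Cc1cc(O[Si](C)(C)C(C)(C)C)c(C=O)c(C)c1CC[C@](C)(O)/C=C/c1cc(OC(C)=O)ccc1OC(C)=O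
F5 | step 16 | 2-[(1E,3S)-5-(3-formyl-4-hydroxy-2,6-dimethylphenyl)-3-hydroxy-3-methylpent-1-en-1-yl]-1,4-phenylene diacetate | Cc1cc(O)c(C=O)c(C)c1CC[C@](C)(O)/C=C/c1cc(OC(C)=O)ccc1OC(C)=O
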